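Two questions stand here: the order of the starting rate in free catalyst, and the share of starting material that has become target in the zeta flask at 29 min.

| flask | starting material | coupling partner | free catalyst | time |
|---|---|---|---|---|
| eta | 200 mM | 300 mM | 1.00 mM |  |
| gamma | 80.0 mM | 180 mM | 1.00 mM |  |
| delta | 200 mM | 300 mM | 1.50 mM |  |
| zeta | 66.0 mM | 900 mM | 1.00 mM | 29 min |

| eta run: time / min | eta run: [target] / mM | gamma run: time / min | gamma run: [target] / mM | delta run: time / min | delta run: [target] / mM |
|---|---|---|---|---|---|
| 1.3 | 9.9 | 1.3 | 6.8 | 1.3 | 14.0 |
| 3.9 | 27.6 | 3.9 | 9.9 | 3.9 | 34.8 |
| 7.5 | 38.0 | 7.5 | 17.1 | 7.5 | 53.4 |
| 12 | 47.4 | 12 | 21.1 | 12 | 67.5 |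
| 17 | 49.2 | 17 | 29.9 | 17 | 73.1 |
| 23 | 53.7 | 23 | 29.4 | 23 | 75.8 |
| 29 | 57.0 | 29 | 28.8 | 29 | 78.8 |

(each reading ± 2 mM)

- Overall: starting material + coupling partner -> target, with free catalyst as catalyst.
- Constant volume, constant temperature.
- What is held in complexes is read along with the free species.
- An order is taken over about fifteen percent of the charge, up and down.

1. apparent order in [free catalyst] of the starting rate, round the charge of the eta run (the rate where two percent of its starting material have turned into target)
2. target in the zeta run at 29 min, as a share of the starting material charged

The order you can estimate from the first readings: at 1.3 min the delta run stands at 1.41 times the target of the eta run on 1.50 times the catalyst, which as a reading makes the order about 0.855, but with a scatter of 2 mM on each reading it tells little more than an order near one.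

For the zeta flask, ask first for the end state. The eta run flattens near 57.0 mM with 143 mM of starting material and 243 mM of coupling partner still present, so neither has run out, and the delta run, on the same charges with more catalyst, stands higher at 78.8 mM, which points to a catalyst giving up. Carry therefore the turnover capacity N, the target made by 29 min per unit of free catalyst charged (a turnover number), which reads 28.8 in the gamma run, 57.0 in the eta run and 52.5 in the delta run.

Now take two extremes. If the catalyst's life ignored coupling partner, N would grow with partner to 144, more than the 66.0 that the starting material, the limiting reagent, allows, and zeta would reach 100%. If partner shortened that life as much as it speeds turnover, it would cancel, N would stay at the gamma value, and zeta would reach 43.6%.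

The eta and gamma runs differ in both charges at once, so their readings of N, 57.0 against 28.8, cannot say how much of that step belongs to coupling partner, and they do not pick an extreme. The zeta flask holds less starting material than the gamma run, which may lower N somewhat, so I hold to a bracket from the gamma run's share, 36.0%, up to 100%.

The forecast says 0.9 and 55%, above the lower end of that bracket, on the grounds that “the data cannot say whether in starting material or coupling partner”.

The flask gives an order of 1.1 and 41.3%.

    free catalyst + starting material ⇌ catalyst-substrate complex, settled at all times (31.60 /M)
    catalyst-substrate complex + coupling partner → target + free catalyst (47.10 /M/min)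
    free catalyst + coupling partner → spent catalyst + coupling partner (1.212 /M/min)
    2 starting material ⇌ idle substrate dimer, settled at all times (29.40 /M)

In the zeta run N comes to 27.2, against 28.8 in the gamma run, although zeta holds 5.00 times the coupling partner. Extra partner raised the pace of turnover and of catalyst loss together. The main reason for the shortfall is the passing of free catalyst + coupling partner into spent catalyst + coupling partner: the same zeta run without that step reaches 100% instead of 41.3%, a difference of 59 percentage points.

(Readings and results stem from a simulated flask for an exercise, noise included.)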